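The flavone is disconnected at the C4a–C5 bond of ring A, because the oxygens at C5, C7 and C8a sit in the 1,3,5-pattern of an acylphloroglucinol whose acyl carbon becomes C4. In a single operation an intramolecular Claisen condensation of an open-chain cinnamoyl 3,5,7-triketo methyl ester closes ring A, makes it aromatic and delivers all three phenolic oxygens together with the intact C2–C3–C4 enone carrying the 3,4,5-trimethoxyphenyl ring B. The precursor is a linear nine-carbon chain: methyl ester, three ketones separated by methylenes, then the (E)-styryl unit. Ring C is closed afterwards by oxidative cyclisation, and the C8 oxygen is introduced last, para to the C5 hydroxyl.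

Key step: step 4

Remark: the target is achiral, so no step has to set a stereocenter. Chalcone 10 has two free hydroxyls ortho to the carbonyl and may close in part to the racemic flavanone 11 on acidic work-up; both forms are taken into step 5, where they converge on flavone 12.

Step 1
Reactants: 1 4-hydroxy-6-methyl-2H-pyran-2-one (triacetic acid lactone)
Product: 2 methyl 3,5-dioxohexanoate
Conditions: Mg(OMe)2 (2.5 equiv), MeOH, reflux; then cold 2 M HCl
Reagents that add atoms: methanol, CO (delivered as magnesium methoxide, C[O-].C[O-].[Mg+2])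
Why: Alkoxide ring opening of a 4-hydroxy-2-pyranone: methoxide attacks the lactone carbonyl and the resulting 3,5-diketo ester is held as a magnesium chelate, which should prevent re-lactonisation until the acidic work-up.

Step 2
Reactants: 3 (E)-3,4,5-trimethoxycinnamic acid
Product: 5 (E)-N-methoxy-N-methyl-3-(3,4,5-trimethoxyphenyl)prop-2-enamide, via acyl imidazolide 4 (not isolated)
Conditions: 1,1'-carbonyldiimidazole (1.1 equiv), CH2Cl2, rt; then MeNH(OMe)·HCl (1.3 equiv), rt
Reagents that add atoms: N,O-dimethylhydroxylamine hydrochloride, CNOC.Cl; 1,1'-carbonyldiimidazole, O=C(n1ccnc1)n1ccnc1 (its imidazole stays only in intermediate 4)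
Why: Weinreb amide synthesis by carbonyldiimidazole activation of the acid and aminolysis of the acyl imidazolide, under near-neutral conditions that should leave the (E)-alkene and the aryl methyl ethers untouched.

Step 3
Reactants: 2 methyl 3,5-dioxohexanoate (1.3 equiv); 5 (E)-N-methoxy-N-methyl-3-(3,4,5-trimethoxyphenyl)prop-2-enamide
Product: 8 methyl (E)-3,5,7-trioxo-9-(3,4,5-trimethoxyphenyl)non-8-enoate, via trilithium trianion 6 (not isolated), via lithium tetrahedral adduct 7 (not isolated)
Conditions: LiN(i-Pr)2 (4.0 equiv), THF, 0 °C; then 5, −78 to −20 °C; pour into cold 1 M HCl; crude 8 used at once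
Reagents that add atoms: lithium diisopropylamide, [Li+].CC(C)[N-]C(C)C (lithium stays only in intermediates 6 and 7)
Why: Harris-type polyanion C-acylation, in which the base removes the C4, C2 and terminal C6 protons in order of acidity and the last-formed, most basic methyl carbanion adds 1,2 to the Weinreb amide; the chelated adduct 7 persists until the cold quench, so double addition, proton transfer from the product and conjugate addition to the cinnamoyl unit should not compete as they could with a methyl ester donor.

Step 4
Reactants: 8 methyl (E)-3,5,7-trioxo-9-(3,4,5-trimethoxyphenyl)non-8-enoate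
Product: 10 (E)-1-(2,4,6-trihydroxyphenyl)-3-(3,4,5-trimethoxyphenyl)prop-2-en-1-one, via cyclic triketone tautomer 9 (not isolated)
Conditions: Mg(OMe)2 (4 equiv), MeOH, rt to 50 °C, N2; then cold 1 M HCl
Reagents that add atoms: none
Why: Magnesium methoxide turns 8 into a chelated magnesium polyenolate with a folded chain, so that C6, the doubly activated carbon between the C5 and C7 ketones, lies next to the ester carbon C1; C6 adds to C1, methoxide leaves to give trione 9, and 9 enolises at once to the aromatic triol, which makes the closure irreversible. The closest known reaction type is the biomimetic Claisen (Dieckmann-type) cyclisation of 3,5,7-triketo esters to acylphloroglucinols, the laboratory counterpart of the chalcone synthase ring closure. Ring A closes in a 6-(enolexo)-exo-trig mode, the ester carbonyl lying outside the new six-membered ring made of chain carbons C1 to C6. No stereocenter is formed and the (E)-alkene is a spectator. The selectivity required is C-acylation of C6 by the ester over the aldol closure of C2 onto the C7 ketone and over O-acylation to a 4-hydroxy-2-pyranone; the substrate should secure it because C7 is a conjugated cinnamoyl ketone tied up as a magnesium enolate chelate and hence a weak electrophile, the ester carbon stays the most electrophilic site, and any pyranone formed is reopened by the same reagent (as in step 1) until it drains into the aromatic product. Because the two ring carbons ortho to the acyl group are equivalent, the new bond becomes C4a–C5 whichever hydroxyl later closes ring C.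

Step 5
Reactants: 10 (E)-1-(2,4,6-trihydroxyphenyl)-3-(3,4,5-trimethoxyphenyl)prop-2-en-1-one
Product: 12 5,7-dihydroxy-2-(3,4,5-trimethoxyphenyl)-4H-chromen-4-one, via racemic flavanone 11 (not isolated)
Conditions: I2 (0.1 equiv), DMSO, 120 °C; aq. Na2S2O3 work-up
Reagents that add atoms: none
Why: Iodine-catalysed oxidative cyclisation of a 2'-hydroxychalcone, in which oxa-Michael addition of an ortho hydroxyl gives flavanone 11, iodine dehydrogenates C2–C3 and dimethyl sulfoxide re-oxidises the hydrogen iodide; the two ortho hydroxyls are equivalent, so only one flavone can form, and the catalytic iodine loading should keep ring iodination of the electron-rich ring A low.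

Step 6
Reactants: 12 5,7-dihydroxy-2-(3,4,5-trimethoxyphenyl)-4H-chromen-4-one
Product: 13 5-hydroxy-7-methoxy-2-(3,4,5-trimethoxyphenyl)-4H-chromen-4-one
Conditions: Me2SO4 (1.05 equiv), K2CO3 (1.5 equiv), acetone, reflux
Reagents that add atoms: dimethyl sulfate, COS(=O)(=O)OC
Why: Williamson methylation should be selective for the 7-hydroxyl, the more acidic vinylogous-acid phenol, because the 5-hydroxyl is locked in a hydrogen bond to the C4 carbonyl and does not react with one equivalent of the reagent under mild carbonate conditions.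

Step 7
Reactants: 13 5-hydroxy-7-methoxy-2-(3,4,5-trimethoxyphenyl)-4H-chromen-4-one
Product: 15 5,8-dihydroxy-7-methoxy-2-(3,4,5-trimethoxyphenyl)-4H-chromen-4-one, via potassium aryl sulfate 14 (not isolated)
Conditions: K2S2O8 (1.5 equiv), aq. KOH, pyridine, 10–20 °C; acidify, remove unreacted 13; then HCl, Na2SO3, 90 °C
Reagents that add atoms: potassium peroxodisulfate, [K+].[K+].[O-]S(=O)(=O)OOS(=O)(=O)[O-]
Why: Elbs persulfate oxidation, in which the C5 phenoxide attacks a peroxide oxygen through its para carbon C8 (the ortho carbon C6 reacts far less) to give aryl sulfate 14, whose S–O bond is then cleaved by warm dilute acid; unreacted 13 is recovered and recycled.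

Step 8
Reactants: 15 5,8-dihydroxy-7-methoxy-2-(3,4,5-trimethoxyphenyl)-4H-chromen-4-one
Product: 16 5,7,8-trimethoxy-2-(3,4,5-trimethoxyphenyl)-4H-chromen-4-one (bannamurpanisin)
Conditions: Me2SO4 (5 equiv), K2CO3 (6 equiv), acetone, reflux, N2
Reagents that add atoms: dimethyl sulfate, COS(=O)(=O)OC
Why: Exhaustive Williamson methylation should etherify the free 8-hydroxyl quickly and the chelated 5-hydroxyl more slowly under forcing carbonate conditions, with air excluded because the 5,8-hydroquinone is oxidisable in base.

Compound list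
1 | 4-hydroxy-6-methyl-2H-pyran-2-one | CC1=CC(O)=CC(=O)O1 | starting material
2 | methyl 3,5-dioxohexanoate | COC(=O)CC(=O)CC(C)=O | intermediate
3 | (E)-3,4,5-trimethoxycinnamic acid | COc1cc(/C=C/C(=O)O)cc(OC)c1OC | starting material
4 | (E)-1-(1H-imidazol-1-yl)-3-(3,4,5-trimethoxyphenyl)prop-2-en-1-one (acyl imidazolide, not isolated) | COc1cc(/C=C/C(=O)n2ccnc2)cc(OC)c1OC | intermediate
5 | (E)-N-methoxy-N-methyl-3-(3,4,5-trimethoxyphenyl)prop-2-enamide | COc1cc(/C=C/C(=O)N(C)OC)cc(OC)c1OC | intermediate
6 | trilithium trianion of methyl 3,5-dioxohexanoate, deprotonated at C2, C4 and C6 (not isolated) | [Li+].[Li+].[Li+].[CH2-]C(=O)[CH-]C(=O)[CH-]C(=O)OC | intermediate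
7 | trilithium salt of methyl (E)-7-hydroxy-7-[methoxy(methyl)amino]-3,5-dioxo-9-(3,4,5-trimethoxyphenyl)non-8-enoate, C7 alkoxide and C2/C4 carbanions, racemic at C7 (not isolated) | [Li+].[Li+].[Li+].COC(=O)[CH-]C(=O)[CH-]C(=O)CC([O-])(/C=C/c1cc(OC)c(OC)c(OC)c1)N(C)OC | intermediate
8 | methyl (E)-3,5,7-trioxo-9-(3,4,5-trimethoxyphenyl)non-8-enoate | COC(=O)CC(=O)CC(=O)CC(=O)/C=C/c1cc(OC)c(OC)c(OC)c1 | intermediate
9 | (E)-2-[3-(3,4,5-trimethoxyphenyl)prop-2-enoyl]cyclohexane-1,3,5-trione (keto tautomer of 10, not isolated) | COc1cc(/C=C/C(=O)C2C(=O)CC(=O)CC2=O)cc(OC)c1OC | intermediate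
10 | (E)-1-(2,4,6-trihydroxyphenyl)-3-(3,4,5-trimethoxyphenyl)prop-2-en-1-one | COc1cc(/C=C/C(=O)c2c(O)cc(O)cc2O)cc(OC)c1OC | intermediate
11 | racemic 5,7-dihydroxy-2-(3,4,5-trimethoxyphenyl)-2,3-dihydro-4H-chromen-4-one (not isolated) | COc1cc(C2CC(=O)c3c(O)cc(O)cc3O2)cc(OC)c1OC | intermediate
12 | 5,7-dihydroxy-2-(3,4,5-trimethoxyphenyl)-4H-chromen-4-one | COc1cc(-c2cc(=O)c3c(O)cc(O)cc3o2)cc(OC)c1OC | intermediate
13 | 5-hydroxy-7-methoxy-2-(3,4,5-trimethoxyphenyl)-4H-chromen-4-one | COc1cc(-c2cc(=O)c3c(O)cc(OC)cc3o2)cc(OC)c1OC | intermediate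
14 | potassium 5-hydroxy-7-methoxy-4-oxo-2-(3,4,5-trimethoxyphenyl)-4H-chromen-8-yl sulfate (not isolated) | [K+].COc1cc(-c2cc(=O)c3c(O)cc(OC)c(OS(=O)(=O)[O-])c3o2)cc(OC)c1OC | intermediate
15 | 5,8-dihydroxy-7-methoxy-2-(3,4,5-trimethoxyphenyl)-4H-chromen-4-one | COc1cc(-c2cc(=O)c3c(O)cc(OC)c(O)c3o2)cc(OC)c1OC | intermediate
16 | 5,7,8-trimethoxy-2-(3,4,5-trimethoxyphenyl)-4H-chromen-4-one (bannamurpanisin) | COc1cc(-c2cc(=O)c3c(OC)cc(OC)c(OC)c3o2)cc(OC)c1OC | target

Total step count: 8.
Longest linear sequence: 7 steps (steps 1, 3, 4, 5, 6, 7, 8; the branch through step 2 is equally long).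

Steps most likely to fail

Step 4. The chain may close in the aldol sense (C2 onto the C7 ketone) to a stilbene carboxylate, or stall by lactonisation or retro-Claisen cleavage. The fallback buys ring A instead of building it; it sets out from Weinreb amide 5 and comes back at chalcone 10. Commercial phloroglucinol is protected (MOMCl, i-Pr2NEt, CH2Cl2) as 1,3,5-tris(methoxymethoxy)benzene F1. F1 is lithiated between two acetal oxygens (n-BuLi, THF, 0 °C) to [2,4,6-tris(methoxymethoxy)phenyl]lithium F2. Addition of F2 to 5 at −78 °C and a cold quench should give (E)-1-[2,4,6-tris(methoxymethoxy)phenyl]-3-(3,4,5-trimethoxyphenyl)prop-2-en-1-one F3. HCl in MeOH at 40 °C removes the three acetals and gives 10, from which step 5 onwards is unchanged.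

Step 3. Trianion formation may be incomplete, the carbanion may add in conjugate fashion, or the product may cyclise during the acidic quench. The fallback replaces the open-chain trianion by a pyranone dianion; it sets out from pyranone 1 and Weinreb amide 5 and comes back at 8. Compound 1 is converted into its dilithio salt (LiN(i-Pr)2, 2.2 equiv, THF/DMPU, −78 to 0 °C), deprotonated at the 4-hydroxyl and the 6-methyl. C-acylation of the methyl carbanion by 5 should give 4-hydroxy-6-[(E)-2-oxo-4-(3,4,5-trimethoxyphenyl)but-3-en-1-yl]-2H-pyran-2-one F4, a storable masked form of the triketo acid. Methanolysis with Mg(OMe)2 in MeOH, as in step 1, opens the lactone to 8; longer exposure to the same reagent would carry it straight on to 10.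

Step 7. Conversion in the persulfate oxidation may be low, and the hydroquinone product may be over-oxidised in alkali. The fallback installs the C8 oxygen by halogenation and copper-mediated methoxylation; it sets out from 13 and comes back at target 16. Methylation of the chelated 5-hydroxyl (Me2SO4, K2CO3, acetone, reflux) gives 5,7-dimethoxy-2-(3,4,5-trimethoxyphenyl)-4H-chromen-4-one F5. Iodination with I2 and CF3CO2Ag in CH2Cl2 is expected at C8, the position flanked by the ring oxygen and the C7 methoxy as is usual for 5,7-dimethoxyflavones, and should give 8-iodo-5,7-dimethoxy-2-(3,4,5-trimethoxyphenyl)-4H-chromen-4-one F6. Ullmann-type methoxylation (NaOMe, CuBr, MeOH/DMF, reflux) then replaces iodine by methoxy to give 16.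

Further compounds
F1 | step 4 | 1,3,5-tris(methoxymethoxy)benzene | COCOc1cc(OCOC)cc(OCOC)c1
F2 | step 4 | [2,4,6-tris(methoxymethoxy)phenyl]lithium | [Li]c1c(OCOC)cc(OCOC)cc1OCOC
F3 | step 4 | (E)-1-[2,4,6-tris(methoxymethoxy)phenyl]-3-(3,4,5-trimethoxyphenyl)prop-2-en-1-one | COCOc1cc(OCOC)c(C(=O)/C=C/c2cc(OC)c(OC)c(OC)c2)c(OCOC)c1
F4 | step 3 | 4-hydroxy-6-[(E)-2-oxo-4-(3,4,5-trimethoxyphenyl)but-3-en-1-yl]-2H-pyran-2-one | COc1cc(/C=C/C(=O)CC2=CC(O)=CC(=O)O2)cc(OC)c1OC
F5 | step 7 | 5,7-dimethoxy-2-(3,4,5-trimethoxyphenyl)-4H-chromen-4-one | COc1cc(-c2cc(=O)c3c(OC)cc(OC)cc3o2)cc(OC)c1OC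
F6 | step 7 | 8-iodo-5,7-dimethoxy-2-(3,4,5-trimethoxyphenyl)-4H-chromen-4-one | COc1cc(-c2cc(=O)c3c(OC)cc(OC)c(I)c3o2)cc(OC)c1OC
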